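**Retrosynthetic overview**

- Target 22 ← O6-acylation of (−)-loliolide 20 ← its benzoate 19 ← return of the C3=C3a double bond to the cis-fused saturated lactone 14 (selenoxide elimination).
- Key disconnection: the C4–C3a bond, which ties the quaternary gem-dimethyl carbon C4 to the butenolide β-carbon C3a lying next to quaternary C7a. It is made by a hydrogen-atom-transfer radical 6-exo cyclisation of the prenyl-type alkene of 13 onto its butenolide.
- 13 ← aldehyde 8 by catalyst-controlled α-benzoyloxylation (sets C6) and isopropylidene Wittig olefination. 8 ← (R)-linalool 1 (supplies C7a) by acrylation, epoxide masking, ring-closing metathesis and periodate cleavage.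
- Ring order: the γ-lactone (butenolide) first in step 3, the cyclohexane second in step 7.

Key step: step 7

Remark: the C6 oxygen is introduced and carried as a benzoate and exchanged for palmitate in steps 10–11, because benzoyl peroxide is the established oxygen source for the catalytic α-acyloxylation and a benzoate, unlike a palmitate, has no α-hydrogens to compete with the lactone in the enolisation of step 8. (R)-(−)-Linalool of high enantiomeric purity is taken as commercial, and atom numbers are those of loliolide (O1, C2, C3, C3a, C4–C7, C7a).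

**Route**

Step 1
Reactants: 1 (R)-linalool; 2 acryloyl chloride
Product: 4 (3R)-3,7-dimethylocta-1,6-dien-3-yl prop-2-enoate (linalyl acrylate), via lithium linalyl oxide 3 (not isolated)
Conditions: n-BuLi, THF, −78 °C; then acryloyl chloride, −78 → 0 °C
Reagents that add atoms: acryloyl chloride (compound 2), C=CC(=O)Cl
Why: O-acylation of the preformed lithium alkoxide overcomes the low reactivity of the tertiary allylic alcohol, and since no bond to the carbinol carbon is broken the (R) centre of linalool is kept and becomes C7a.

Step 2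
Reactants: 4 linalyl acrylate
Product: 5 (3R)-5-(3,3-dimethyloxiran-2-yl)-3-methylpent-1-en-3-yl prop-2-enoate (both epimers at the oxirane carbon)
Conditions: mCPBA, NaHCO3, CH2Cl2, 0 °C
Reagents that add atoms: mCPBA, O=C(OO)c1cccc(Cl)c1
Why: Prilezhaev epoxidation selects the electron-rich trisubstituted alkene over the vinyl and acrylate groups; this masks the alkene that would otherwise close a cyclopentene in step 3, acylating first prevents a free tertiary hydroxyl from opening the epoxide, and the unselective new centre is excised in step 4.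

Step 3
Reactants: 5 epoxy acrylate
Product: 6 (5R)-5-[2-(3,3-dimethyloxiran-2-yl)ethyl]-5-methylfuran-2(5H)-one
Conditions: second-generation Grubbs catalyst, (H2IMes)(PCy3)Cl2Ru=CHPh (5 mol%), CH2Cl2 (0.01 M), 40 °C
Reagents that add atoms: none
Why: Ring-closing metathesis of the vinyl group with the acrylate, helped by the quaternary carbon between them, closes the γ,γ-disubstituted butenolide with loss of ethylene, and the epoxide is inert to the ruthenium carbene.

Step 4
Reactants: 6 epoxy butenolide
Product: 8 3-[(2R)-2-methyl-5-oxo-2,5-dihydrofuran-2-yl]propanal, via vicinal diol 7 (not isolated)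
Conditions: H5IO6, THF/H2O, 0 → 23 °C
Reagents that add atoms: none
Why: Acid-mediated opening of the trisubstituted epoxide by water at its tertiary carbon gives the diol, which periodate cleaves (Malaprade reaction) to the aldehyde and acetone without affecting the butenolide.

Step 5
Reactants: 8 butenolide aldehyde; 9 dibenzoyl peroxide
Product: 10 (2R)-3-[(2R)-2-methyl-5-oxo-2,5-dihydrofuran-2-yl]-1-oxopropan-2-yl benzoate
Conditions: (R)-2-tritylpyrrolidine (10 mol%), (PhCO2)2, hydroquinone (10 mol%), THF, 0 °C
Reagents that add atoms: dibenzoyl peroxide (compound 9), O=C(OOC(=O)c1ccccc1)c1ccccc1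
Why: In this enamine-catalysed α-benzoyloxylation the E-enamine attacks the peroxide O–O bond from the face not shielded by the trityl group, which for the (R)-catalyst should give the (2R) centre (future C6) under catalyst control; the oxygen arrives already acylated, so no free C6 hydroxyl is ever placed where it could add to the butenolide.

Step 6
Reactants: 10 α-benzoyloxy aldehyde; 11 isopropyltriphenylphosphonium iodide
Product: 13 (2R)-4-methyl-1-[(2R)-2-methyl-5-oxo-2,5-dihydrofuran-2-yl]pent-3-en-2-yl benzoate, via isopropylidenetriphenylphosphorane 12 (not isolated)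
Conditions: 11, n-BuLi, THF, 0 °C; the ylide solution added to 10, THF, −78 → −20 °C
Reagents that add atoms: isopropyltriphenylphosphonium iodide (compound 11), CC(C)[P+](c1ccccc1)(c1ccccc1)c1ccccc1.[I-]
Why: Wittig olefination of the aldehyde by the non-stabilised ylide is much faster at −78 °C than ylide addition to the butenolide or the benzoate; the butenolide has no γ-hydrogen to lose, inverse addition keeps the base-sensitive C6 centre from epimerising, and the two identical methyl groups leave no alkene geometry to control.

Step 7
Reactants: 13 allylic benzoate butenolide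
Product: 14 (3aS,6S,7aR)-4,4,7a-trimethyl-2-oxooctahydro-1-benzofuran-6-yl benzoate
Conditions: Fe(acac)3 (30 mol%), PhSiH3, EtOH/(CH2OH)2, 60 °C, 0.02 M
Reagents that add atoms: none
Why: The iron hydride formed from Fe(acac)3 (trivalent iron) and PhSiH3 in ethanol delivers a hydrogen atom to C5 of the trisubstituted alkene, the tertiary C4 radical adds to the butenolide β-carbon C3a, and the C3 radical next to the lactone carbonyl is reduced by divalent iron to an enolate that the solvent protonates. The closest known reaction type is the Mukaiyama-type metal-hydride hydrogen-atom-transfer reductive coupling of an unactivated alkene with an electron-poor alkene (Giese-type radical conjugate addition), used here intramolecularly. The cyclohexane ring is closed in the 6-exo-trig mode by the C4–C3a bond. The new stereocentre C3a should be (S), with cis ring fusion (H-3a and the C7a methyl group on the same face), because the four-atom tether C7–C6–C5–C4 hangs from C7a and can reach only the butenolide face that carries it; C6 and C7a are not touched. The step needs hydrogen-atom transfer to the prenyl-type alkene and not to the butenolide, which the preference of the iron hydride for electron-rich alkenes that give tertiary radicals should secure; it also needs ring closure to outrun reduction of the C4 radical, which the polarity match of a nucleophilic tertiary radical with an electrophilic β-carbon, the early transition state of radical addition (tolerant of the quaternary neighbours C4 and C7a) and dilution should secure.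

Step 8
Reactants: 14 saturated lactone; 15 benzeneselenenyl bromide
Product: 17 (3R,3aS,6S,7aR)-4,4,7a-trimethyl-2-oxo-3-(phenylselanyl)octahydro-1-benzofuran-6-yl benzoate, via lithium lactone enolate 16 (not isolated)
Conditions: LiN(iPr)2, THF, −78 °C; PhSeBr, −78 °C
Reagents that add atoms: benzeneselenenyl bromide (compound 15), Br[Se]c1ccccc1
Why: The lactone is the only enolisable carbonyl group, and electrophilic selenenylation of its lithium enolate should occur on the face of C3 away from C4, placing selenium cis to H-3a as the later syn-elimination requires.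

Step 9
Reactants: 17 α-phenylselanyl lactone
Product: 19 (6S,7aR)-4,4,7a-trimethyl-2-oxo-2,4,5,6,7,7a-hexahydro-1-benzofuran-6-yl benzoate (loliolide benzoate), via selenoxide 18 (not isolated)
Conditions: H2O2 (30% aq), pyridine, CH2Cl2, 0 → 23 °C
Reagents that add atoms: none
Why: Oxidation to the selenoxide and its spontaneous syn-elimination toward H-3a, the only β-hydrogen, restore the C3=C3a double bond and remove the temporary C3 and C3a centres.

Step 10
Reactants: 19 loliolide benzoate
Product: 20 (−)-loliolide, (6S,7aR)-6-hydroxy-4,4,7a-trimethyl-5,6,7,7a-tetrahydro-1-benzofuran-2(4H)-one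
Conditions: K2CO3 (0.5 equiv), MeOH, 23 °C; NH4Cl aq
Reagents that add atoms: none
Why: Base-catalysed transesterification removes the benzoate, while the β,β-disubstituted butenolide resists conjugate addition and any lactone methanolysis is reversed on work-up because the Z-configured hydroxy ester relactonises.

Step 11
Reactants: 20 (−)-loliolide; 21 palmitoyl chloride
Product: 22 (−)-3-O-palmitoylloliolide, (6S,7aR)-4,4,7a-trimethyl-2-oxo-2,4,5,6,7,7a-hexahydro-1-benzofuran-6-yl hexadecanoate
Conditions: palmitoyl chloride, Et3N, DMAP (10 mol%), CH2Cl2, 0 → 23 °C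
Reagents that add atoms: palmitoyl chloride (compound 21), CCCCCCCCCCCCCCCC(=O)Cl
Why: DMAP-catalysed acylation of the secondary C6 hydroxyl breaks no bond to carbon, so both stereocentres are kept and the target results.

**Compound list**

1 | (R)-linalool | C=C[C@](C)(O)CCC=C(C)C | starting material
2 | acryloyl chloride | C=CC(=O)Cl | starting material
3 | lithium (3R)-3,7-dimethylocta-1,6-dien-3-olate | [Li]O[C@@](C)(C=C)CCC=C(C)C | intermediate (not isolated)
4 | (3R)-3,7-dimethylocta-1,6-dien-3-yl prop-2-enoate | C=CC(=O)O[C@@](C)(C=C)CCC=C(C)C | intermediate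
5 | (3R)-5-(3,3-dimethyloxiran-2-yl)-3-methylpent-1-en-3-yl prop-2-enoate, both oxirane epimers | C=CC(=O)O[C@@](C)(C=C)CCC1OC1(C)C | intermediate
6 | (5R)-5-[2-(3,3-dimethyloxiran-2-yl)ethyl]-5-methylfuran-2(5H)-one, both oxirane epimers | CC1(C)OC1CC[C@@]2(C)OC(=O)C=C2 | intermediate
7 | (5R)-5-(3,4-dihydroxy-4-methylpentyl)-5-methylfuran-2(5H)-one, both carbinol epimers | CC(C)(O)C(O)CC[C@@]1(C)OC(=O)C=C1 | intermediate (not isolated)
8 | 3-[(2R)-2-methyl-5-oxo-2,5-dihydrofuran-2-yl]propanal | O=CCC[C@@]1(C)OC(=O)C=C1 | intermediate
9 | dibenzoyl peroxide | O=C(OOC(=O)c1ccccc1)c1ccccc1 | starting material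
10 | (2R)-3-[(2R)-2-methyl-5-oxo-2,5-dihydrofuran-2-yl]-1-oxopropan-2-yl benzoate | O=C(O[C@@H](C=O)C[C@@]1(C)OC(=O)C=C1)c1ccccc1 | intermediate
11 | isopropyltriphenylphosphonium iodide | CC(C)[P+](c1ccccc1)(c1ccccc1)c1ccccc1.[I-] | starting material
12 | isopropylidenetriphenylphosphorane | CC(C)=P(c1ccccc1)(c1ccccc1)c1ccccc1 | intermediate (not isolated)
13 | (2R)-4-methyl-1-[(2R)-2-methyl-5-oxo-2,5-dihydrofuran-2-yl]pent-3-en-2-yl benzoate | O=C(O[C@@H](C=C(C)C)C[C@@]1(C)OC(=O)C=C1)c1ccccc1 | intermediate
14 | (3aS,6S,7aR)-4,4,7a-trimethyl-2-oxooctahydro-1-benzofuran-6-yl benzoate | O=C(O[C@H]1CC(C)(C)[C@@H]2CC(=O)O[C@]2(C)C1)c1ccccc1 | intermediate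
15 | benzeneselenenyl bromide | Br[Se]c1ccccc1 | starting material
16 | lithium (3aS,6S,7aR)-6-(benzoyloxy)-4,4,7a-trimethyl-3a,4,5,6,7,7a-hexahydro-1-benzofuran-2-olate | O=C(O[C@H]1CC(C)(C)[C@@H]2C=C(O[Li])O[C@]2(C)C1)c1ccccc1 | intermediate (not isolated)
17 | (3R,3aS,6S,7aR)-4,4,7a-trimethyl-2-oxo-3-(phenylselanyl)octahydro-1-benzofuran-6-yl benzoate | O=C(O[C@H]1CC(C)(C)[C@@H]2[C@@H]([Se]c3ccccc3)C(=O)O[C@]2(C)C1)c1ccccc1 | intermediate
18 | (3R,3aS,6S,7aR)-3-(benzeneseleninyl)-4,4,7a-trimethyl-2-oxooctahydro-1-benzofuran-6-yl benzoate, both selenium epimers | O=C(O[C@H]1CC(C)(C)[C@@H]2[C@@H]([Se](=O)c3ccccc3)C(=O)O[C@]2(C)C1)c1ccccc1 | intermediate (not isolated)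
19 | (6S,7aR)-4,4,7a-trimethyl-2-oxo-2,4,5,6,7,7a-hexahydro-1-benzofuran-6-yl benzoate | O=C(O[C@H]1CC(C)(C)C2=CC(=O)O[C@]2(C)C1)c1ccccc1 | intermediate
20 | (−)-loliolide | O[C@H]1CC(C)(C)C2=CC(=O)O[C@]2(C)C1 | intermediate
21 | palmitoyl chloride | CCCCCCCCCCCCCCCC(=O)Cl | starting material
22 | (−)-3-O-palmitoylloliolide | CCCCCCCCCCCCCCCC(=O)O[C@H]1CC(C)(C)C2=CC(=O)O[C@]2(C)C1 | target

**Step count**

Total: 11 steps. Longest linear sequence: 11 steps, from (R)-linalool 1.

**Steps most likely to fail**

1. Step 7 (key cyclisation). The hydride may transfer its hydrogen atom to the butenolide instead of the prenyl-type alkene (conjugate reduction), or the C4 radical may be reduced before it closes the hindered C4–C3a bond (plain hydrogenation of the side chain). Slow solvolysis of the allylic benzoate in warm ethanol is a further drain.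
   Fallback, setting out from 13 and returning at 14: the same C4 radical is generated without any hydride donor and with the butenolide as the only alkene left.
   - The trisubstituted alkene of 13 is epoxidised (mCPBA, NaHCO3, CH2Cl2, 0 °C; the butenolide is inert to peracid) to (1R)-1-(3,3-dimethyloxiran-2-yl)-2-[(2R)-2-methyl-5-oxo-2,5-dihydrofuran-2-yl]ethyl benzoate F1.
   - (C5H5)2TiCl, a trivalent titanium reagent made from (C5H5)2TiCl2 and Zn dust in THF, opens the epoxide homolytically toward the tertiary C4 radical (Nugent–RajanBabu reaction). This radical is trapped only slowly by the titanium reagent, so 6-exo addition to C3a, reduction of the C3 radical to a titanium enolate and a mildly acidic quench (to keep the benzoate on O6) should give the cis-fused (3aS,6R,7aR)-5-hydroxy-4,4,7a-trimethyl-2-oxooctahydro-1-benzofuran-6-yl benzoate F2.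
   - The extra C5 hydroxyl is removed by Barton–McCombie deoxygenation: 1,1'-thiocarbonyldiimidazole (toluene, 80 °C) gives the imidazolylthiocarbonyl derivative F3, and Bu3SnH/AIBN (toluene, 110 °C) then gives 14.

2. Step 6 (Wittig olefination). The basic ylide may epimerise the α-benzoyloxy aldehyde at C6 before it adds, or attack the butenolide in a conjugate sense.
   Fallback, setting out from 10 and returning at 13: a two-stage, non-basic construction of the alkene.
   - Takai–Lombardo methylenation of 10 (Zn, CH2Br2, TiCl4, THF/CH2Cl2, 0 °C) should give (2R)-1-[(2R)-2-methyl-5-oxo-2,5-dihydrofuran-2-yl]but-3-en-2-yl benzoate F4 without touching the acidic α-hydrogen.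
   - Cross-metathesis of F4 with excess 2-methylbut-2-ene (second-generation Grubbs catalyst, (H2IMes)(PCy3)Cl2Ru=CHPh, 40 °C) should give 13 with loss of propene; the electron-poor butenolide alkene next to a quaternary carbon does not take part.

3. Step 5 (α-benzoyloxylation). The peroxide may oxidise the amine catalyst, so that an uncatalysed or radical background path sets C6 with poor facial selectivity; the product aldehyde may also lose configurational purity on handling.
   Fallback, setting out from 8 and returning at 13: the oxygen is delivered as a persistent nitroxyl radical, which does not destroy the amine catalyst.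
   - α-Oxyamination of 8 with TEMPO under combined CuCl2·2H2O (10 mol%) and chiral imidazolidinone trifluoroacetate catalysis (air, acetone, −10 °C), using the catalyst enantiomer that gives the (2R) centre, should give the configurationally robust (2R)-3-[(2R)-2-methyl-5-oxo-2,5-dihydrofuran-2-yl]-2-[(2,2,6,6-tetramethylpiperidin-1-yl)oxy]propanal F5.
   - Wittig olefination of F5 with ylide 12 as in step 6 gives (5R)-5-methyl-5-{(2R)-4-methyl-2-[(2,2,6,6-tetramethylpiperidin-1-yl)oxy]pent-3-en-1-yl}furan-2(5H)-one F6.
   - Zn/AcOH cleaves the N–O bond to (5R)-5-[(2R)-2-hydroxy-4-methylpent-3-en-1-yl]-5-methylfuran-2(5H)-one F7.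
   - F7 is benzoylated at once (PhCOCl, pyridine, 0 °C), before the free hydroxyl can add to the butenolide, to give 13.

**Further compounds**

F1 | step 7 | (1R)-1-(3,3-dimethyloxiran-2-yl)-2-[(2R)-2-methyl-5-oxo-2,5-dihydrofuran-2-yl]ethyl benzoate, both oxirane epimers | O=C(O[C@@H](C1OC1(C)C)C[C@@]2(C)OC(=O)C=C2)c1ccccc1
F2 | step 7 | (3aS,6R,7aR)-5-hydroxy-4,4,7a-trimethyl-2-oxooctahydro-1-benzofuran-6-yl benzoate, both C5 epimers | O=C(O[C@H]1C(O)C(C)(C)[C@@H]2CC(=O)O[C@]2(C)C1)c1ccccc1
F3 | step 7 | (3aS,6R,7aR)-5-[(1H-imidazol-1-ylcarbonothioyl)oxy]-4,4,7a-trimethyl-2-oxooctahydro-1-benzofuran-6-yl benzoate, both C5 epimers | O=C(O[C@H]1C(OC(=S)n3ccnc3)C(C)(C)[C@@H]2CC(=O)O[C@]2(C)C1)c1ccccc1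
F4 | step 6 | (2R)-1-[(2R)-2-methyl-5-oxo-2,5-dihydrofuran-2-yl]but-3-en-2-yl benzoate | O=C(O[C@@H](C=C)C[C@@]1(C)OC(=O)C=C1)c1ccccc1
F5 | step 5 | (2R)-3-[(2R)-2-methyl-5-oxo-2,5-dihydrofuran-2-yl]-2-[(2,2,6,6-tetramethylpiperidin-1-yl)oxy]propanal | CC1(C)CCCC(C)(C)N1O[C@@H](C=O)C[C@@]2(C)OC(=O)C=C2
F6 | step 5 | (5R)-5-methyl-5-{(2R)-4-methyl-2-[(2,2,6,6-tetramethylpiperidin-1-yl)oxy]pent-3-en-1-yl}furan-2(5H)-one | CC1(C)CCCC(C)(C)N1O[C@@H](C=C(C)C)C[C@@]2(C)OC(=O)C=C2
F7 | step 5 | (5R)-5-[(2R)-2-hydroxy-4-methylpent-3-en-1-yl]-5-methylfuran-2(5H)-one | O[C@@H](C=C(C)C)C[C@@]1(C)OC(=O)C=C1
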